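**Assumptions:** 3-bromo-5-methoxyphenol, (R)-but-3-en-2-ol and 3,5-dimethoxystyrene are commercial. In the Claisen step the C3a′ (desired) isomer predominates and is separable. Both meta substituents on the central ring bias the rearrangement toward C3a′: the OMe is para to it and the alkenyl group is adjacent to it.

## Retrosynthetic overview
- Target 17 comes from global O-demethylation of 16. Compound 16 comes from a Heck installation of the 3,5-dimethoxystyryl group on aryl bromide 15.
- Compound 15 has both dihydrobenzofuran rings closed last, by acid-mediated trans-selective cyclisation of bis-carbinol 14. Compound 14 comes from ArMgBr addition to bis-lactol 12, which comes from ozonolysis of bis-propenyl phenol 11.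
- Key step: a double aromatic Claisen [3,3] rearrangement of bis(allyl aryl ether) 10. It forms both C3–C3a and C3′–C3a′ bonds on the central resorcinol ring and transfers the stereochemistry of two (R)-but-3-en-2-ol-derived carbinol centres to C3 and C3′.
- C2 and C2′ are then set trans to C3 and C3′ by thermodynamic control. Ether 10 is assembled from simple phenols, styrenes and (R)-but-3-en-2-ol.

## Route

**Step 1**
Reactants: 1 (4-bromophenol), 2 ((R)-but-3-en-2-ol)
Product: 3 ((S)-but-3-en-2-yl 4-bromophenyl ether)
Conditions: PPh3, DIAD, THF, 0 °C → rt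
Reagents that add atoms: none
Why: Mitsunobu etherification of a secondary allylic alcohol by a phenol proceeds by SN2 with inversion, so (R)-alcohol gives (S)-ether.

**Step 2**
Reactants: 4 (3-bromo-5-methoxyphenol), 5 (potassium vinyltrifluoroborate)
Product: 6 (3-methoxy-5-vinylphenol)
Conditions: PdCl2(dppf), Cs2CO3, THF/H2O, 80 °C
Reagents that add atoms: none beyond reactant 5 (supplies the vinyl group)
Why: Suzuki–Miyaura vinylation tolerates the free phenol.

**Step 3**
Reactants: 6, 3
Product: 7 (3-[(1E,3S)-3-(4-bromophenoxy)but-1-enyl]-5-methoxyphenol)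
Conditions: Grubbs II (5 mol %), CH2Cl2, 40 °C; 3 in excess
Reagents that add atoms: none (ethylene is lost)
Why: Cross-metathesis of a styrene with a terminal allylic aryl ether gives the E-1,2-disubstituted alkene and leaves the stereocentre untouched.

**Step 4**
Reactants: 8 (3,5-dimethoxystyrene), 2
Product: 9 ((R,E)-4-(3,5-dimethoxyphenyl)but-3-en-2-ol)
Conditions: Grubbs II (5 mol %), CH2Cl2, 40 °C; 2 in excess
Reagents that add atoms: none
Why: E-selective cross-metathesis with the free allylic alcohol keeps the (R) carbinol centre.

**Step 5**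
Reactants: 7 (phenol), 9
Product: 10 (central aryl bis-ether with two (S)-1-methylallyl aryl ether units)
Conditions: PPh3, DIAD, THF, 0 °C → rt
Reagents that add atoms: none
Why: Mitsunobu inversion converts the (R)-alcohol 9 into the (S)-allylic aryl ether, giving the Claisen precursor with both O–CH(CH3) centres (S).

**Step 6 (key step)**
Reactants: 10
Product: 11 (2-[(S-configured) 1-(3,5-dimethoxyphenyl)but-2-enyl]-3-[1-(5-bromo-2-hydroxyphenyl)but-2-enyl]-5-methoxyphenol, E-alkenes)
Conditions: o-dichlorobenzene, BHT, 190 °C, sealed tube, 18 h; chromatography removes the C7′ regioisomer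
Reagents that add atoms: none (isomerisation)
Why: Each aromatic Claisen [3,3] rearrangement runs through a chair transition state with an E-alkene and an equatorial CH3, so the configuration at the carbinol carbon sets the new benzylic carbon. (S)-Ether gives (S) C3 and C3′ in the target numbering, and the 4-bromophenol ring has two equivalent ortho positions.

**Step 7**
Reactants: 11
Product: 12 (bis-lactol, 2-hydroxy-2,3-dihydrobenzofuran rings, anomeric mixture)
Conditions: O3, CH2Cl2, −78 °C; then Me2S, −78 °C → rt
Reagents that add atoms: ozone, O=[O+][O-] (supplies the aldehyde and lactol O)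
Why: Ozonolysis cleaves the 1,2-disubstituted propenyl alkenes faster than the electron-rich arenes, and each aldehyde is trapped immediately by its ortho phenol as a lactol, which protects the α-stereocentre.

**Step 8**
Reactants: 12, 13 (4-methoxyphenylmagnesium bromide)
Product: 14 (bis(4-methoxyphenyl)carbinol, free phenols, carbinol epimers)
Conditions: 13 (10 equiv), THF, −78 → 0 °C; NH4Cl work-up
Reagents that add atoms: none beyond reactant 13
Why: Addition of ArMgBr to the aldehyde forms of the lactols forms the C2–aryl bond, and the carbinol configuration is irrelevant because it is reset in the next step.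

**Step 9**
Reactants: 14
Product: 15 (bis-trans-2,3-diaryl-dihydrobenzofuran aryl bromide)
Conditions: p-TsOH·H2O (20 mol %), CH2Cl2, 0.01 M, 0 °C → rt
Reagents that add atoms: none (loses 2 H2O)
Why: Acid ionises the p-methoxybenzylic alcohol, and each phenol closes 5-exo onto the cation. Under reversible conditions the trans-2,3-diaryl ring is favoured, so C2 and C2′ are set (S) relative to the existing C3 and C3′.

**Step 10**
Reactants: 15, 8
Product: 16 (permethylated target)
Conditions: Pd(OAc)2, P(o-tol)3, Et3N, DMF, 110 °C
Reagents that add atoms: none beyond reactant 8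
Why: The Mizoroki–Heck reaction gives the E-stilbene from the electron-rich aryl bromide; no free phenols remain at this stage, and the saturated stereocentres are unaffected.

**Step 11**
Reactants: 16
Product: 17 (trans-diptoindonesin B)
Conditions: BBr3 (about 20 equiv), CH2Cl2, −78 °C → rt; MeOH/H2O quench
Reagents that add atoms: none (Me–O cleavage only; the new O–H hydrogens come from work-up)
Why: BBr3 cleaves all seven aryl methyl ethers and leaves the cyclic aryl alkyl ethers, the E-alkene and the stereocentres intact under cold, controlled conditions.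

## Compound list
1 | 4-bromophenol | Oc1ccc(Br)cc1 | starting material
2 | (R)-but-3-en-2-ol | C[C@@H](O)C=C | starting material
3 | (S)-but-3-en-2-yl 4-bromophenyl ether | C[C@H](Oc1ccc(Br)cc1)C=C | intermediate
4 | 3-bromo-5-methoxyphenol | COc1cc(O)cc(Br)c1 | starting material
5 | potassium vinyltrifluoroborate | [K+].C=C[B-](F)(F)F | starting material
6 | 3-methoxy-5-vinylphenol | COc1cc(O)cc(C=C)c1 | intermediate
7 | 3-[(1E,3S)-3-(4-bromophenoxy)but-1-enyl]-5-methoxyphenol | C[C@@H](/C=C/c1cc(O)cc(OC)c1)Oc1ccc(Br)cc1 | intermediate
8 | 3,5-dimethoxystyrene | COc1cc(C=C)cc(OC)c1 | starting material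
9 | (R,E)-4-(3,5-dimethoxyphenyl)but-3-en-2-ol | C[C@@H](O)/C=C/c1cc(OC)cc(OC)c1 | intermediate
10 | bis(allyl aryl ether) Claisen precursor | C[C@@H](/C=C/c1cc(OC)cc(OC)c1)Oc1cc(OC)cc(/C=C/[C@H](C)Oc2ccc(Br)cc2)c1 | intermediate
11 | bis(o-propenyl) phenol from double Claisen | COc1cc([C@@H](c2cc(Br)ccc2O)/C=C/C)c([C@H](c2cc(OC)cc(OC)c2)/C=C/C)c(O)c1 | intermediate
12 | bis-lactol (anomeric mixture) | COc1cc([C@@H]2C(O)Oc3ccc(Br)cc32)c2c(c1)OC(O)[C@H]2c1cc(OC)cc(OC)c1 | intermediate
13 | 4-methoxyphenylmagnesium bromide | COc1ccc([Mg]Br)cc1 | starting material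
14 | bis-carbinol (carbinol epimer mixture) | COc1cc([C@@H](c2cc(Br)ccc2O)C(O)c2ccc(OC)cc2)c([C@H](c2cc(OC)cc(OC)c2)C(O)c2ccc(OC)cc2)c(O)c1 | intermediate
15 | bis-trans-dihydrobenzofuran aryl bromide | COc1ccc([C@H]2Oc3ccc(Br)cc3[C@@H]2c2cc(OC)cc3c2[C@H](c2cc(OC)cc(OC)c2)[C@@H](c2ccc(OC)cc2)O3)cc1 | intermediate
16 | permethylated trans-diptoindonesin B | COc1ccc([C@H]2Oc3ccc(/C=C/c4cc(OC)cc(OC)c4)cc3[C@@H]2c2cc(OC)cc3c2[C@H](c2cc(OC)cc(OC)c2)[C@@H](c2ccc(OC)cc2)O3)cc1 | intermediate
17 | trans-diptoindonesin B | Oc1ccc([C@H]2Oc3ccc(/C=C/c4cc(O)cc(O)c4)cc3[C@@H]2c2cc(O)cc3c2[C@H](c2cc(O)cc(O)c2)[C@@H](c2ccc(O)cc2)O3)cc1 | target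

## Totals
Total steps: 11. Longest linear sequence: 9 (Steps 2, 3, 5, 6, 7, 8, 9, 10, 11).

## Three steps most likely to fail
1. **Step 6 (double Claisen).** The C3a′/C7′ regioselectivity may be poor, and the second rearrangement is hindered by the first. Fallback: use a central ring with the C7′ position blocked by Br, rearrange the two allyl ethers sequentially, and remove the Br by Li–halogen exchange and protonation after the rings are closed.
2. **Step 8 (ArMgBr addition to an α,α-diaryl aldehyde, as the lactol).** The basic Grignard may epimerise C3 or C3′, or add poorly to the congested bis-lactol. Fallback: add 4-methoxyphenylboronic acid to the aldehyde by achiral Rh(I) catalysis under neutral conditions.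
3. **Step 5 (Mitsunobu on a secondary cinnamyl-type alcohol).** Partial SN1 or SN2′ reaction would erode the configuration of the carbinol centre that sets C3′. Fallback: convert (R)-9 to its mesylate and displace it with the caesium phenoxide of 7 (SN2 with inversion, no betaine intermediate).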